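Ring B holds a carboxyl on C1 and an (R)-2-acyloxypropyl chain on C6; tied together, these are a 3-methyl-3,4-dihydroisocoumarin. The plan therefore cuts the aryl C6–CH2 bond and the lactone C(=O)–O bond back to 2,4-bis(benzyloxy)benzoic acid, whose single open ortho position is C6–H, and (R)-propylene oxide. One palladium-catalysed, carboxylate-directed C–H alkylation with lactonisation forms both bonds and the ring, carries the epoxide stereocentre through untouched, and stores acid and alcohol of ring B as one lactone. After hydroxide opening, alcohol and acid are esterified in turn; both hindered benzoates arise by Mitsunobu inversion of tert-butyl (S)-3-hydroxybutanoate, and one hydrogenolysis removes six benzyl ethers.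

Key step: step 2

Remark: rings are called A (orsellinate), B (central resorcylate) and C (terminal resorcinol), ring B is numbered from its carboxyl-bearing carbon C1, and all four carbinol carbons of the target are R.

Step 1
Reactants: 1 2,4-dihydroxybenzoic acid; 2 benzyl bromide
Product: 4 2,4-bis(benzyloxy)benzoic acid, via benzyl 2,4-bis(benzyloxy)benzoate 3 (not isolated)
Conditions: BnBr (3.3 equiv), K2CO3, DMSO, 50 °C; then KOH, H2O, 80 °C, same flask; HCl to pH 2
Reagents that add atoms: benzyl bromide (2), BrCc1ccccc1; potassium hydroxide, [K+].[OH-]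
Why: Williamson O-benzylation of both phenoxides and of the carboxylate, then saponification of the benzyl ester (acyl–oxygen cleavage, so one carboxyl oxygen comes from hydroxide), should leave the aryl benzyl ethers intact and give the acid with C6–H as its only free ortho position.

Step 2
Reactants: 4 2,4-bis(benzyloxy)benzoic acid; 5 (R)-propylene oxide
Product: 7 (R)-6,8-bis(benzyloxy)-3-methyl-3,4-dihydroisocoumarin, via open-chain hydroxy acid 6 (not isolated)
Conditions: Pd(OAc)2 (5 mol%), N-acetyl-L-tert-leucine (10 mol%), KOAc (1 equiv), (R)-propylene oxide (3 equiv), HFIP, 25–40 °C, sealed tube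
Reagents that add atoms: (R)-propylene oxide (5), C[C@@H]1CO1
Why: The potassium carboxylate of 4 binds divalent palladium and, with the N-acetyl amino acid as internal base, concerted metalation–deprotonation at C6–H gives a five-membered palladacycle; its aryl–palladium bond then opens the epoxide by backside attack at the CH2 carbon, a redox-neutral event that keeps palladium divalent and needs no oxidant. The closest known reaction type is the palladium-catalysed, carboxylate-directed ortho C–H alkylation of benzoic acids by terminal epoxides, which delivers 3-substituted 3,4-dihydroisocoumarins. The one new ring closes by 6-exo-trig attack of the freed secondary oxygen of 6 on the carboxyl carbon, with loss of water. No stereocentre is created: C3 of 7 is the CH(CH3)–O carbon of 5, whose C–O bond is never broken, so R is carried over. Site selectivity rests on the carboxylate director and on C2 being blocked by a benzyloxy group, which leaves C6–H as the only ortho C–H; the palladium–carbon bond prefers the sterically open CH2 end of the epoxide over the methyl-bearing carbon, and the mild temperature should hold back protodecarboxylation of the electron-rich acid.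

Step 3
Reactants: 7 (R)-6,8-bis(benzyloxy)-3-methyl-3,4-dihydroisocoumarin; 8 allyl bromide
Product: 10 allyl 2,4-bis(benzyloxy)-6-[(R)-2-hydroxypropyl]benzoate, via potassium hydroxy carboxylate 9 (not isolated)
Conditions: KOH (1.0 equiv), dioxane/H2O, 80 °C; evaporate; allyl bromide, DMF, 0 °C to rt; cold neutral work-up
Reagents that add atoms: potassium hydroxide, [K+].[OH-]; allyl bromide (8), C=CCBr
Why: Saponification opens the lactone by acyl substitution to carboxylate 9, which cannot reclose, and SN2 O-allylation of that carboxylate builds the hindered ester from the oxygen side while the neutral secondary alcohol stays free; the C–O bond at the R centre is not involved.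

Step 4
Reactants: 11 orsellinic acid; 2 benzyl bromide
Product: 13 2,4-bis(benzyloxy)-6-methylbenzoic acid, via benzyl 2,4-bis(benzyloxy)-6-methylbenzoate 12 (not isolated)
Conditions: BnBr (3.3 equiv), K2CO3, DMSO, 50 °C; then KOH, H2O, 100 °C, same flask; HCl to pH 2 at 0 °C
Reagents that add atoms: benzyl bromide (2), BrCc1ccccc1; potassium hydroxide, [K+].[OH-]
Why: Williamson O-benzylation followed by saponification as in step 1; the di-ortho-substituted benzyl ester needs hotter hydroxide in aqueous DMSO, which aryl benzyl ethers tolerate (hydroxide oxygen is incorporated if cleavage is at the acyl carbon).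

Step 5
Reactants: 13 2,4-bis(benzyloxy)-6-methylbenzoic acid; 14 tert-butyl (S)-3-hydroxybutanoate
Product: 15 tert-butyl (R)-3-{[2,4-bis(benzyloxy)-6-methylbenzoyl]oxy}butanoate
Conditions: PPh3, DIAD, 14 (1.5 equiv), toluene, 0 °C to rt
Reagents that add atoms: tert-butyl (S)-3-hydroxybutanoate (14), C[C@H](O)CC(=O)OC(C)(C)C
Why: Mitsunobu esterification, in which the carboxylate of 13 displaces the oxyphosphonium group of activated 14 by SN2 at the carbinol carbon, so the crowding of the carboxyl carbon does not matter and the S centre is inverted to R; an excess of the cheap hydroxy ester covers loss by elimination to tert-butyl crotonate.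

Step 6
Reactants: 15 tert-butyl (R)-3-{[2,4-bis(benzyloxy)-6-methylbenzoyl]oxy}butanoate
Product: 16 (R)-3-{[2,4-bis(benzyloxy)-6-methylbenzoyl]oxy}butanoic acid
Conditions: TFA/CH2Cl2 (1:4), 0 °C to rt
Reagents that add atoms: none
Why: Acidolysis of the tert-butyl ester by alkyl–oxygen cleavage (the tert-butyl cation leaves as isobutene) frees the acid without touching the hindered benzoate, the aryl benzyl ethers on the ester-deactivated ring or the stereocentre.

Step 7
Reactants: 10 allyl 2,4-bis(benzyloxy)-6-[(R)-2-hydroxypropyl]benzoate; 16 (R)-3-{[2,4-bis(benzyloxy)-6-methylbenzoyl]oxy}butanoic acid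
Product: 17 allyl ester of the ring A–hydroxybutanoate–ring B acid (ring B side-chain oxygen acylated by 16; full name in the list)
Conditions: EDC·HCl, DMAP (0.2 equiv), CH2Cl2, 0 °C
Reagents that add atoms: acid 16, Cc1cc(OCc2ccccc2)cc(OCc2ccccc2)c1C(=O)O[C@H](C)CC(=O)O
Why: Steglich esterification (carbodiimide activation, DMAP acyl transfer) of an unhindered aliphatic acid with the secondary alcohol forms the ester at the acyl carbon with retention at both R centres; low temperature and substoichiometric DMAP limit β-elimination of the activated acid and reclosure of 10 to the lactone.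

Step 8
Reactants: 17 allyl ester of the ring A–hydroxybutanoate–ring B acid
Product: 18 ring A–hydroxybutanoate–ring B acid (free benzoic acid on ring B; full name in the list)
Conditions: Pd(PPh3)4 (5 mol%), morpholine, THF, rt; citric acid work-up
Reagents that add atoms: none
Why: Tsuji–Trost deallylation, in which zerovalent palladium ionises the allyl ester at the allyl carbon to a π-allyl complex that morpholine captures, so the shielded carboxyl is freed without a nucleophile at any carbonyl and the other esters and benzyl ethers stay intact.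

Step 9
Reactants: 18 ring A–hydroxybutanoate–ring B acid; 14 tert-butyl (S)-3-hydroxybutanoate
Product: 19 tert-butyl (R)-3-(aroyloxy)butanoate of acid 18 (full name in the list)
Conditions: PPh3, DIAD, 14 (2 equiv), toluene, 0 °C to rt
Reagents that add atoms: tert-butyl (S)-3-hydroxybutanoate (14), C[C@H](O)CC(=O)OC(C)(C)C
Why: Mitsunobu esterification as in step 5, where the di-ortho-substituted ring B carboxylate acts only as nucleophile in an SN2 displacement at the carbinol carbon of activated 14 (S to R by inversion), which avoids activating the carboxyl that sits next to the acyloxypropyl chain.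

Step 10
Reactants: 19 tert-butyl ester
Product: 20 (R)-3-(aroyloxy)butanoic acid of the ring A–hydroxybutanoate–ring B unit (full name in the list)
Conditions: TFA/CH2Cl2 (1:4), 0 °C to rt
Reagents that add atoms: none
Why: Acidolysis of the tert-butyl ester by alkyl–oxygen cleavage as in step 6; the three other esters are not ionisable and both benzyloxy-bearing rings are deactivated by their ester carbonyls.

Step 11
Reactants: 21 5-bromoresorcinol; 2 benzyl bromide
Product: 22 1,3-bis(benzyloxy)-5-bromobenzene
Conditions: BnBr (2.2 equiv), K2CO3, DMF, 60 °C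
Reagents that add atoms: benzyl bromide (2), BrCc1ccccc1
Why: Williamson ether synthesis on two unhindered phenoxides, with the aryl bromide inert under these conditions.

Step 12
Reactants: 22 1,3-bis(benzyloxy)-5-bromobenzene; 5 (R)-propylene oxide
Product: 24 (R)-1-[3,5-bis(benzyloxy)phenyl]propan-2-ol, via aryl Grignard reagent 23 (not isolated)
Conditions: Mg, THF, 50 °C; then CuBr·SMe2 (10 mol%), (R)-propylene oxide, THF, −30 to 0 °C; 1 M HCl
Reagents that add atoms: (R)-propylene oxide (5), C[C@@H]1CO1
Why: Magnesium insertion gives the aryl Grignard reagent and copper-catalysed SN2 opening of the epoxide at its CH2 terminus forms the aryl–CH2 bond; the C–O bond at the stereocentre is untouched, so R is retained.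

Step 13
Reactants: 20 (R)-3-(aroyloxy)butanoic acid; 24 (R)-1-[3,5-bis(benzyloxy)phenyl]propan-2-ol
Product: 25 hexa-O-benzyl hansforester A
Conditions: EDC·HCl, DMAP (0.2 equiv), CH2Cl2, 0 °C to rt
Reagents that add atoms: alcohol 24, C[C@@H](O)Cc1cc(OCc2ccccc2)cc(OCc2ccccc2)c1
Why: Steglich esterification of an aliphatic acid with an unhindered secondary alcohol at the acyl carbon, with retention at all four R centres; low temperature limits β-elimination of the activated acid.

Step 14
Reactants: 25 hexa-O-benzyl hansforester A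
Product: 26 hansforester A
Conditions: H2 (1 atm), 10% Pd/C, EtOAc, rt
Reagents that add atoms: none
Why: Heterogeneous hydrogenolysis cleaves the six aryl benzyl ethers, whereas the four esters (two aryl carboxylates, two alkyl carboxylates on homobenzylic, not benzylic, carbons) are inert to hydrogen and no stereocentre is touched.

Compound list
1 | 2,4-dihydroxybenzoic acid | O=C(O)c1ccc(O)cc1O | starting material
2 | benzyl bromide | BrCc1ccccc1 | starting material
3 | benzyl 2,4-bis(benzyloxy)benzoate | O=C(OCc1ccccc1)c1ccc(OCc2ccccc2)cc1OCc1ccccc1 | intermediate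
4 | 2,4-bis(benzyloxy)benzoic acid | O=C(O)c1ccc(OCc2ccccc2)cc1OCc1ccccc1 | intermediate
5 | (R)-propylene oxide | C[C@@H]1CO1 | starting material
6 | 2,4-bis(benzyloxy)-6-[(R)-2-hydroxypropyl]benzoic acid (open-chain alkylation product, present as its carboxylate) | C[C@@H](O)Cc1cc(OCc2ccccc2)cc(OCc2ccccc2)c1C(=O)O | intermediate
7 | (R)-6,8-bis(benzyloxy)-3-methyl-3,4-dihydroisocoumarin | C[C@@H]1Cc2cc(OCc3ccccc3)cc(OCc3ccccc3)c2C(=O)O1 | intermediate
8 | allyl bromide | C=CCBr | starting material
9 | potassium 2,4-bis(benzyloxy)-6-[(R)-2-hydroxypropyl]benzoate | C[C@@H](O)Cc1cc(OCc2ccccc2)cc(OCc2ccccc2)c1C(=O)[O-].[K+] | intermediate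
10 | allyl 2,4-bis(benzyloxy)-6-[(R)-2-hydroxypropyl]benzoate | C[C@@H](O)Cc1cc(OCc2ccccc2)cc(OCc2ccccc2)c1C(=O)OCC=C | intermediate
11 | orsellinic acid (2,4-dihydroxy-6-methylbenzoic acid) | Cc1cc(O)cc(O)c1C(=O)O | starting material
12 | benzyl 2,4-bis(benzyloxy)-6-methylbenzoate | Cc1cc(OCc2ccccc2)cc(OCc2ccccc2)c1C(=O)OCc1ccccc1 | intermediate
13 | 2,4-bis(benzyloxy)-6-methylbenzoic acid | Cc1cc(OCc2ccccc2)cc(OCc2ccccc2)c1C(=O)O | intermediate
14 | tert-butyl (S)-3-hydroxybutanoate | C[C@H](O)CC(=O)OC(C)(C)C | starting material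
15 | tert-butyl (R)-3-{[2,4-bis(benzyloxy)-6-methylbenzoyl]oxy}butanoate | Cc1cc(OCc2ccccc2)cc(OCc2ccccc2)c1C(=O)O[C@H](C)CC(=O)OC(C)(C)C | intermediate
16 | (R)-3-{[2,4-bis(benzyloxy)-6-methylbenzoyl]oxy}butanoic acid | Cc1cc(OCc2ccccc2)cc(OCc2ccccc2)c1C(=O)O[C@H](C)CC(=O)O | intermediate
17 | allyl 2,4-bis(benzyloxy)-6-[(R)-2-({(R)-3-[(2,4-bis(benzyloxy)-6-methylbenzoyl)oxy]butanoyl}oxy)propyl]benzoate | Cc1cc(OCc2ccccc2)cc(OCc2ccccc2)c1C(=O)O[C@H](C)CC(=O)O[C@H](C)Cc1cc(OCc2ccccc2)cc(OCc2ccccc2)c1C(=O)OCC=C | intermediate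
18 | 2,4-bis(benzyloxy)-6-[(R)-2-({(R)-3-[(2,4-bis(benzyloxy)-6-methylbenzoyl)oxy]butanoyl}oxy)propyl]benzoic acid | Cc1cc(OCc2ccccc2)cc(OCc2ccccc2)c1C(=O)O[C@H](C)CC(=O)O[C@H](C)Cc1cc(OCc2ccccc2)cc(OCc2ccccc2)c1C(=O)O | intermediate
19 | tert-butyl (R)-3-({2,4-bis(benzyloxy)-6-[(R)-2-({(R)-3-[(2,4-bis(benzyloxy)-6-methylbenzoyl)oxy]butanoyl}oxy)propyl]benzoyl}oxy)butanoate | Cc1cc(OCc2ccccc2)cc(OCc2ccccc2)c1C(=O)O[C@H](C)CC(=O)O[C@H](C)Cc1cc(OCc2ccccc2)cc(OCc2ccccc2)c1C(=O)O[C@H](C)CC(=O)OC(C)(C)C | intermediate
20 | (R)-3-({2,4-bis(benzyloxy)-6-[(R)-2-({(R)-3-[(2,4-bis(benzyloxy)-6-methylbenzoyl)oxy]butanoyl}oxy)propyl]benzoyl}oxy)butanoic acid | Cc1cc(OCc2ccccc2)cc(OCc2ccccc2)c1C(=O)O[C@H](C)CC(=O)O[C@H](C)Cc1cc(OCc2ccccc2)cc(OCc2ccccc2)c1C(=O)O[C@H](C)CC(=O)O | intermediate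
21 | 5-bromoresorcinol (5-bromobenzene-1,3-diol) | Oc1cc(O)cc(Br)c1 | starting material
22 | 1,3-bis(benzyloxy)-5-bromobenzene | Brc1cc(OCc2ccccc2)cc(OCc2ccccc2)c1 | intermediate
23 | [3,5-bis(benzyloxy)phenyl]magnesium bromide | Br[Mg]c1cc(OCc2ccccc2)cc(OCc2ccccc2)c1 | intermediate
24 | (R)-1-[3,5-bis(benzyloxy)phenyl]propan-2-ol | C[C@@H](O)Cc1cc(OCc2ccccc2)cc(OCc2ccccc2)c1 | intermediate
25 | (R)-1-[3,5-bis(benzyloxy)phenyl]propan-2-yl (R)-3-({2,4-bis(benzyloxy)-6-[(R)-2-({(R)-3-[(2,4-bis(benzyloxy)-6-methylbenzoyl)oxy]butanoyl}oxy)propyl]benzoyl}oxy)butanoate (hexa-O-benzyl hansforester A) | Cc1cc(OCc2ccccc2)cc(OCc2ccccc2)c1C(=O)O[C@H](C)CC(=O)O[C@H](C)Cc1cc(OCc2ccccc2)cc(OCc2ccccc2)c1C(=O)O[C@H](C)CC(=O)O[C@H](C)Cc1cc(OCc2ccccc2)cc(OCc2ccccc2)c1 | intermediate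
26 | hansforester A | Cc1cc(O)cc(O)c1C(=O)O[C@H](C)CC(=O)O[C@H](C)Cc1cc(O)cc(O)c1C(=O)O[C@H](C)CC(=O)O[C@H](C)Cc1cc(O)cc(O)c1 | target

Total steps: 14
Longest linear sequence: 9 steps (1, 2, 3, 7, 8, 9, 10, 13, 14)

Steps most likely to fail

Step 2. Palladation at C6–H may be outrun by protodecarboxylation of the electron-rich acid at palladium, by solvolytic opening of the volatile epoxide, or by catalyst arrest through chelation of the ortho benzyloxy oxygen, so that little lactone forms. The fallback sets out from compound 24 and comes back at compound 7. NBS (1.0 equiv, MeCN, 0 °C) should brominate 24 at the ring carbon flanked by the side chain and one benzyloxy group, giving (R)-1-[3,5-bis(benzyloxy)-2-bromophenyl]propan-2-ol F1. n-BuLi (2.2 equiv, THF, −78 °C) deprotonates the hydroxyl and exchanges bromine for lithium to give lithium (R)-1-[3,5-bis(benzyloxy)-2-lithiophenyl]propan-2-olate F2, which is quenched with CO2. Acidification with HCl gives hydroxy acid 6, which closes to lactone 7 (catalytic TsOH in toluene if needed). The aryl–CH2 bond then comes from the Grignard opening of step 12 and the carboxyl from aryllithium carboxylation.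

Step 9. The activated hydroxy ester may undergo E2 elimination to tert-butyl crotonate while the shielded ring B carboxylate attacks only slowly, so that acid 18 is returned. The fallback sets out from compound 18 and comes back at compound 20. Mitsunobu esterification of 18 with bought (S)-pent-4-en-2-ol (PPh3, DIAD, toluene, 0 °C to rt), an alcohol with no carbonyl to acidify the neighbouring C–H, should give with inversion the (R)-pent-4-en-2-yl benzoate F3. Lemieux–Johnson cleavage (catalytic OsO4, NaIO4, 2,6-lutidine, dioxane/H2O) gives the (R)-4-oxobutan-2-yl benzoate F4, and Pinnick oxidation (NaClO2, NaH2PO4, 2-methylbut-2-ene, t-BuOH/H2O) gives acid 20 directly, which makes step 10 unnecessary.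

Step 7. Alcohol 10 may reclose to lactone 7 with loss of allyl alcohol under DMAP faster than it is acylated, and the activated acid may lose the orsellinate by β-elimination. The fallback sets out from compound 4 and comes back at compound 17. Steps 2 and 3 are run with bought (S)-propylene oxide, which gives via 2,4-bis(benzyloxy)-6-[(S)-2-hydroxypropyl]benzoic acid F5 the lactone (S)-6,8-bis(benzyloxy)-3-methyl-3,4-dihydroisocoumarin F6, and then via potassium 2,4-bis(benzyloxy)-6-[(S)-2-hydroxypropyl]benzoate F7 the ester allyl 2,4-bis(benzyloxy)-6-[(S)-2-hydroxypropyl]benzoate F8. Mitsunobu esterification of F8 with acid 16 (PPh3, DIAD, toluene, 0 °C) then forms the ester at the carbinol carbon with inversion (S to R) and gives 17. The hydroxyl is turned into a leaving group under near-neutral conditions and the acid is never activated at its carbonyl, so neither failure process has a path.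

Further compounds
F1 | step 2 | (R)-1-[3,5-bis(benzyloxy)-2-bromophenyl]propan-2-ol | C[C@@H](O)Cc1cc(OCc2ccccc2)cc(OCc2ccccc2)c1Br
F2 | step 2 | lithium (R)-1-[3,5-bis(benzyloxy)-2-lithiophenyl]propan-2-olate | C[C@@H](O[Li])Cc1cc(OCc2ccccc2)cc(OCc2ccccc2)c1[Li]
F3 | step 9 | (R)-pent-4-en-2-yl 2,4-bis(benzyloxy)-6-[(R)-2-({(R)-3-[(2,4-bis(benzyloxy)-6-methylbenzoyl)oxy]butanoyl}oxy)propyl]benzoate | Cc1cc(OCc2ccccc2)cc(OCc2ccccc2)c1C(=O)O[C@H](C)CC(=O)O[C@H](C)Cc1cc(OCc2ccccc2)cc(OCc2ccccc2)c1C(=O)O[C@H](C)CC=C
F4 | step 9 | (R)-4-oxobutan-2-yl 2,4-bis(benzyloxy)-6-[(R)-2-({(R)-3-[(2,4-bis(benzyloxy)-6-methylbenzoyl)oxy]butanoyl}oxy)propyl]benzoate | Cc1cc(OCc2ccccc2)cc(OCc2ccccc2)c1C(=O)O[C@H](C)CC(=O)O[C@H](C)Cc1cc(OCc2ccccc2)cc(OCc2ccccc2)c1C(=O)O[C@H](C)CC=O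
F5 | step 7 | 2,4-bis(benzyloxy)-6-[(S)-2-hydroxypropyl]benzoic acid | C[C@H](O)Cc1cc(OCc2ccccc2)cc(OCc2ccccc2)c1C(=O)O
F6 | step 7 | (S)-6,8-bis(benzyloxy)-3-methyl-3,4-dihydroisocoumarin | C[C@H]1Cc2cc(OCc3ccccc3)cc(OCc3ccccc3)c2C(=O)O1
F7 | step 7 | potassium 2,4-bis(benzyloxy)-6-[(S)-2-hydroxypropyl]benzoate | C[C@H](O)Cc1cc(OCc2ccccc2)cc(OCc2ccccc2)c1C(=O)[O-].[K+]
F8 | step 7 | allyl 2,4-bis(benzyloxy)-6-[(S)-2-hydroxypropyl]benzoate | C[C@H](O)Cc1cc(OCc2ccccc2)cc(OCc2ccccc2)c1C(=O)OCC=C
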